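The α‑methylene‑γ‑butyrolactone (ring O–C6–C7–C11–C12) is built from carbon dioxide. In the key step an alkenyl boronate at C11 is carboxylated under copper catalysis, and the acrylate carboxylate at once displaces a mesylate at C6 with inversion. The C11–C12 bond and the lactone O–C6 bond thus form in one operation. The step exploits the 1,1‑disubstituted alkene C11=C13 and the oxygen‑bearing C6 that lies between C7 and the C4–C5 epoxide. Its precursor is an open‑chain (6R)‑mesylate carrying the vinyl epoxide, made by a copper‑catalysed allene–aldehyde–diboron coupling. A chromium‑mediated dienoate addition, two acylations and ring‑closing metathesis at C2=C3 then close the ten‑membered ring.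

Key step: step 10

Numbering: C1–C10 are the ring carbons (germacrane numbering), C11 the lactone α‑carbon, C12 the lactone carbonyl, C13 the exocyclic methylene, C14 the ester carbon, C15 the methyl on C4.

Assumption: in step 13 the ligand antipode written is taken to be the one that gives the drawn configuration; the sense of induction must be checked on a model and the mirror‑image ligand used if it is opposite. In step 8 the sense of induction must also be checked on a model.

Step 1
Reactants: 1 (E)-3-methylpent-2-en-4-yn-1-ol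
Product: 2 [(2R,3R)-3-ethynyl-3-methyloxiran-2-yl]methanol
Conditions: Ti(OiPr)4 (10 mol %), D-(−)-diethyl tartrate (12 mol %), t-BuOOH, 4 Å MS, CH2Cl2, −20 °C
Reagents that add atoms: tert-butyl hydroperoxide, CC(C)(C)OO
Why: Sharpless asymmetric epoxidation of the primary E-allylic alcohol, in which the titanium D-tartrate complex should deliver oxygen to the face that gives the (2R,3R)-epoxide (C5 and C4 of the target) and the E geometry of 1 places the methyl group cis to the carbinol carbon.

Step 2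
Reactants: 2 [(2R,3R)-3-ethynyl-3-methyloxiran-2-yl]methanol
Product: 3 [(2R,3R)-3-ethenyl-3-methyloxiran-2-yl]methanol
Conditions: H2 (1 atm), Pd/CaCO3 poisoned with Pb(OAc)2, quinoline, EtOAc, 0 °C
Reagents that add atoms: none
Why: Lindlar semihydrogenation should stop at the terminal alkene because the poisoned catalyst leaves the epoxide and the new vinyl group alone, and no stereocentre is touched.

Step 3
Reactants: 3 [(2R,3R)-3-ethenyl-3-methyloxiran-2-yl]methanol
Product: 4 (2S,3R)-3-ethenyl-3-methyloxirane-2-carbaldehyde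
Conditions: TEMPO (10 mol %), PhI(OAc)2, CH2Cl2, 23 °C; used as a solution
Reagents that add atoms: none
Why: TEMPO-catalysed oxidation with PhI(OAc)2 takes the primary alcohol to the aldehyde under neutral conditions, so the epoxide survives and C5, alpha to the new carbonyl, should not epimerise.

Step 4
Reactants: 5 (R)-2,2-dimethyl-1,3-dioxolane-4-carbaldehyde
Product: 6 (S)-4-ethynyl-2,2-dimethyl-1,3-dioxolane
Conditions: dimethyl (1-diazo-2-oxopropyl)phosphonate, K2CO3, MeOH, 0 to 23 °C
Reagents that add atoms: dimethyl (1-diazo-2-oxopropyl)phosphonate, COP(=O)(OC)C(=[N+]=[N-])C(C)=O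
Why: Ohira–Bestmann (Seyferth–Gilbert) homologation converts the aldehyde into the terminal alkyne under mild methanolysis conditions that leave the alpha-alkoxy stereocentre (C8 of the target) intact.

Step 5
Reactants: 6 (S)-4-ethynyl-2,2-dimethyl-1,3-dioxolane
Product: 8 (S)-2,2-dimethyl-4-(propa-1,2-dien-1-yl)-1,3-dioxolane, via Mannich base 7 (not isolated)
Conditions: (CH2O)n, CuI (50 mol %), dicyclohexylamine, 1,4-dioxane, reflux
Reagents that add atoms: formaldehyde (as paraformaldehyde), C=O
Why: Crabbé homologation, in which a copper-mediated Mannich reaction gives the propargylic amine that then undergoes a 1,5-hydride shift and fragmentation to the terminal allene without touching the stereocentre.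

Step 6
Reactants: 8 (S)-2,2-dimethyl-4-(propa-1,2-dien-1-yl)-1,3-dioxolane
Product: 9 (S)-penta-3,4-diene-1,2-diol
Conditions: AcOH/H2O (4:1), 40 °C
Reagents that add atoms: none
Why: Acid-catalysed hydrolysis of the terminal isopropylidene acetal is done here, before any acid-labile epoxide is present, and the allene is inert to aqueous acetic acid.

Step 7
Reactants: 9 (S)-penta-3,4-diene-1,2-diol
Product: 10 (S)-4,5-bis(triethylsilyloxy)penta-1,2-diene
Conditions: Et3SiCl, imidazole, DMF, 0 to 23 °C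
Reagents that add atoms: chlorotriethylsilane, CC[Si](Cl)(CC)CC
Why: Silylation of both hydroxyl groups gives ethers that should survive the bases of steps 8 to 10, allow the one-step oxidation of the primary ether in step 11 and come off with buffered fluoride.

Step 8
Reactants: 4 (2S,3R)-3-ethenyl-3-methyloxirane-2-carbaldehyde; 10 (S)-4,5-bis(triethylsilyloxy)penta-1,2-diene
Product: 12 (1R,2S,3S)-1-[(2R,3R)-3-ethenyl-3-methyloxiran-2-yl]-2-[1-(4,4,5,5-tetramethyl-1,3,2-dioxaborolan-2-yl)ethenyl]-3,4-bis(triethylsilyloxy)butan-1-ol, via O-boryl ether 11 (not isolated)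
Conditions: CuCl (5 mol %), Ph-BPE (6 mol %, matched enantiomer), NaOt-Bu (20 mol %), B2pin2 (1.1 equiv), THF, 22 °C; then aqueous NH4Cl
Reagents that add atoms: bis(pinacolato)diboron, CC1(C)OB(OC1(C)C)B1OC(C)(C)C(C)(C)O1
Why: Borylative allene–aldehyde coupling, in which copper–boryl addition to the terminal C=C of 10 gives a Z-configured 2-boryl allylcopper that adds through its substituted carbon to 4 in a closed chair transition state, so that C6 and C7 form syn, the aldehyde reacts on the Felkin–Anh face anti to the C5–O bond of the epoxide (reinforced by the chiral bisphosphine) and C8 is expected to place its C8–C9 bond anti to the forming bond.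

Step 9
Reactants: 12 (1R,2S,3S)-1-[(2R,3R)-3-ethenyl-3-methyloxiran-2-yl]-2-[1-(4,4,5,5-tetramethyl-1,3,2-dioxaborolan-2-yl)ethenyl]-3,4-bis(triethylsilyloxy)butan-1-ol
Product: 13 (1R,2R,3S)-1-[(2R,3R)-3-ethenyl-3-methyloxiran-2-yl]-2-[1-(4,4,5,5-tetramethyl-1,3,2-dioxaborolan-2-yl)ethenyl]-3,4-bis(triethylsilyloxy)butyl methanesulfonate
Conditions: MsCl, Et3N, CH2Cl2, −20 °C
Reagents that add atoms: methanesulfonyl chloride, CS(=O)(=O)Cl
Why: Sulfonylation through the sulfene turns the hindered C6 oxygen into a leaving group with retention at carbon, and the alkenyl boronate and the epoxide are inert to these conditions.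

Step 10
Reactants: 13 (1R,2R,3S)-1-[(2R,3R)-3-ethenyl-3-methyloxiran-2-yl]-2-[1-(4,4,5,5-tetramethyl-1,3,2-dioxaborolan-2-yl)ethenyl]-3,4-bis(triethylsilyloxy)butyl methanesulfonate
Product: 15 (4S,5S)-4-[(1S)-1,2-bis(triethylsilyloxy)ethyl]-5-[(2R,3R)-3-ethenyl-3-methyloxiran-2-yl]-3-methylideneoxolan-2-one, via potassium carboxylate 14 (not isolated)
Conditions: [(IPr)CuCl] (5 mol %; IPr = 1,3-bis(2,6-diisopropylphenyl)imidazol-2-ylidene), KOMe (1.1 equiv), CO2 (1 atm), THF, 23 then 60 °C
Reagents that add atoms: carbon dioxide, O=C=O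
Why: Methoxide adds to boron of 13, the ate complex passes the alkenyl group to (IPr)Cu, CO2 inserts into the Cu–C bond to make the C11–C12 bond, and the acrylate carboxylate, released as potassium salt 14, displaces the neighbouring C6 mesylate to make the O–C6 bond. The closest known reaction types are the NHC–copper-catalysed carboxylation of alkenylboronic esters with CO2 and the invertive lactonisation of γ-sulfonyloxy carboxylates, here run as one operation. The lactone ring closes in the 5-exo-tet mode. C6 is the only stereocentre that changes: backside SN2 attack inverts the (6R)-mesylate carbon set in step 8 to the (6S) lactone carbon, trans to the C7–C8 bond, while C4, C5, C7 and C8 are untouched. The step needs carboxylation to outrun E2 loss of the mesylate and O-alkylation at C6 to win over opening of the C4–C5 epoxide; the alkoxide is held on boron and is never free in excess, five-membered closure onto a sulfonate should be faster than six-membered attack on the unactivated epoxide carbon C5, and CO2 should trap the alkenylcopper before it reaches the mesylate or the vinyl epoxide.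

Step 11
Reactants: 15 (4S,5S)-4-[(1S)-1,2-bis(triethylsilyloxy)ethyl]-5-[(2R,3R)-3-ethenyl-3-methyloxiran-2-yl]-3-methylideneoxolan-2-one
Product: 16 (2S)-2-[(2S,3S)-2-[(2R,3R)-3-ethenyl-3-methyloxiran-2-yl]-4-methylidene-5-oxooxolan-3-yl]-2-(triethylsilyloxy)acetaldehyde
Conditions: (COCl)2, DMSO, CH2Cl2, −78 to −40 °C; then Et3N, −78 to 0 °C
Reagents that add atoms: none
Why: Under Swern conditions the chlorosulfonium salt cleaves the less hindered primary triethylsilyl ether and oxidises it in the same pot (oxidative desilylation) while the secondary silyl ether at C8 stays on, so the alpha-silyloxy aldehyde is reached without acid.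

Step 12
Reactants: 17 methyl 2-(triphenylphosphoranylidene)acetate; 18 acrolein
Product: 20 methyl (2Z)-2-iodopenta-2,4-dienoate, via iodo ylide 19 (not isolated)
Conditions: N-iodosuccinimide, CH2Cl2, −20 °C; then acrolein, −20 to 23 °C, dark
Reagents that add atoms: N-iodosuccinimide, O=C1CCC(=O)N1I
Why: Iodination of the stabilised ylide gives the iodo ylide, whose Wittig reaction with acrolein should place the ester trans to the vinyl group (Z-iodide), as is usual for stabilised alpha-halo ylides.

Step 13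
Reactants: 16 (2S)-2-[(2S,3S)-2-[(2R,3R)-3-ethenyl-3-methyloxiran-2-yl]-4-methylidene-5-oxooxolan-3-yl]-2-(triethylsilyloxy)acetaldehyde; 20 methyl (2Z)-2-iodopenta-2,4-dienoate
Product: 21 methyl (2E)-2-[(1S,2S)-2-[(2S,3S)-2-[(2R,3R)-3-ethenyl-3-methyloxiran-2-yl]-4-methylidene-5-oxooxolan-3-yl]-1-hydroxy-2-(triethylsilyloxy)ethyl]penta-2,4-dienoate
Conditions: CrCl2 (3 equiv), N-{2-[(4S)-4-isopropyl-4,5-dihydro-1,3-oxazol-2-yl]-6-methoxyphenyl}methanesulfonamide (3.3 equiv), Et3N (3.3 equiv), NiCl2 (5 mol %), THF, 23 °C; then aqueous work-up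
Reagents that add atoms: none
Why: Nozaki–Hiyama–Kishi coupling, in which nickel-catalysed activation of the C–I bond and transfer to chromium give an alkenylchromium that adds only to the aldehyde with retention of the alkene geometry (C9 cis to C2), while the chiral sulfonamide–chromium complex is relied on to give the 8,9-syn (9S) carbinol against the modest Felkin preference of the aldehyde.

Step 14
Reactants: 21 methyl (2E)-2-[(1S,2S)-2-[(2S,3S)-2-[(2R,3R)-3-ethenyl-3-methyloxiran-2-yl]-4-methylidene-5-oxooxolan-3-yl]-1-hydroxy-2-(triethylsilyloxy)ethyl]penta-2,4-dienoate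
Product: 22 methyl (2E)-2-[(1S,2S)-1-(acetyloxy)-2-[(2S,3S)-2-[(2R,3R)-3-ethenyl-3-methyloxiran-2-yl]-4-methylidene-5-oxooxolan-3-yl]-2-(triethylsilyloxy)ethyl]penta-2,4-dienoate
Conditions: Ac2O, DMAP (cat.), pyridine, CH2Cl2, 0 °C
Reagents that add atoms: acetic anhydride, CC(=O)OC(C)=O
Why: DMAP-catalysed acetylation of the secondary allylic alcohol proceeds with retention at C9, and the mild base should neither add to the methylene lactone nor move the silyl group.

Step 15
Reactants: 22 methyl (2E)-2-[(1S,2S)-1-(acetyloxy)-2-[(2S,3S)-2-[(2R,3R)-3-ethenyl-3-methyloxiran-2-yl]-4-methylidene-5-oxooxolan-3-yl]-2-(triethylsilyloxy)ethyl]penta-2,4-dienoate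
Product: 23 methyl (2E)-2-[(1S,2S)-1-(acetyloxy)-2-[(2S,3R)-2-[(2R,3R)-3-ethenyl-3-methyloxiran-2-yl]-4-methylidene-5-oxooxolan-3-yl]-2-hydroxyethyl]penta-2,4-dienoate
Conditions: Bu4NF/AcOH (1:1), THF, 0 °C
Reagents that add atoms: none
Why: Fluoride buffered with acetic acid removes the secondary triethylsilyl ether without opening the vinyl epoxide, shifting the acetate or adding to the methylene lactone.

Step 16
Reactants: 24 (E)-2-methylbut-2-en-1-ol
Product: 25 [(2S,3S)-2,3-dimethyloxiran-2-yl]methanol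
Conditions: Ti(OiPr)4 (10 mol %), L-(+)-diethyl tartrate (12 mol %), t-BuOOH, 4 Å MS, CH2Cl2, −20 °C
Reagents that add atoms: tert-butyl hydroperoxide, CC(C)(C)OO
Why: Sharpless asymmetric epoxidation with the L-tartrate catalyst should give the (2S,3S)-epoxy alcohol, and the E geometry of the alkene keeps the two methyl groups cis on the oxirane.

Step 17
Reactants: 25 [(2S,3S)-2,3-dimethyloxiran-2-yl]methanol
Product: 27 (2R,3S)-2,3-dimethyloxirane-2-carboxylic acid, via epoxy aldehyde 26 (not isolated)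
Conditions: TEMPO (20 mol %), PhI(OAc)2 (2.2 equiv), MeCN/H2O (1:1), 23 °C
Reagents that add atoms: water, O
Why: TEMPO/PhI(OAc)2 oxidation in aqueous acetonitrile takes the primary alcohol through the aldehyde hydrate to the carboxylic acid without touching the epoxide or its two stereocentres.

Step 18
Reactants: 23 methyl (2E)-2-[(1S,2S)-1-(acetyloxy)-2-[(2S,3R)-2-[(2R,3R)-3-ethenyl-3-methyloxiran-2-yl]-4-methylidene-5-oxooxolan-3-yl]-2-hydroxyethyl]penta-2,4-dienoate; 27 (2R,3S)-2,3-dimethyloxirane-2-carboxylic acid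
Product: 29 methyl (2E)-2-[(1S,2S)-1-(acetyloxy)-2-{[(2R,3S)-2,3-dimethyloxirane-2-carbonyl]oxy}-2-[(2S,3R)-2-[(2R,3R)-3-ethenyl-3-methyloxiran-2-yl]-4-methylidene-5-oxooxolan-3-yl]ethyl]penta-2,4-dienoate, via mixed anhydride 28 (not isolated)
Conditions: 27, 2,4,6-trichlorobenzoyl chloride, Et3N, THF, 23 °C; then 23, DMAP, toluene, 23 °C
Reagents that add atoms: none
Why: Yamaguchi esterification through the mixed anhydride acylates the hindered C8 hydroxyl with retention at C8 and at both oxirane centres of the acid, under conditions mild enough for the vinyl epoxide and the methylene lactone.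

Step 19
Reactants: 29 methyl (2E)-2-[(1S,2S)-1-(acetyloxy)-2-{[(2R,3S)-2,3-dimethyloxirane-2-carbonyl]oxy}-2-[(2S,3R)-2-[(2R,3R)-3-ethenyl-3-methyloxiran-2-yl]-4-methylidene-5-oxooxolan-3-yl]ethyl]penta-2,4-dienoate
Product: 30 target CNP0229507.5
Conditions: second-generation Grubbs catalyst (10 mol %), toluene (1 mM), 80 °C
Reagents that add atoms: none
Why: Ring-closing metathesis joins the two monosubstituted vinyl groups with loss of ethene; the ten-membered ring can hold the new C2=C3 bond only as the Z alkene, the trans-fused lactone and the epoxide bring the chain ends together, and the electron-poor lactone methylene and the trisubstituted enoate are poor partners for the ruthenium carbene.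

Compound list
1 | (E)-3-methylpent-2-en-4-yn-1-ol | C#C/C(C)=C/CO | starting material
2 | [(2R,3R)-3-ethynyl-3-methyloxiran-2-yl]methanol | C#C[C@@]1(C)O[C@@H]1CO | intermediate
3 | [(2R,3R)-3-ethenyl-3-methyloxiran-2-yl]methanol | C=C[C@@]1(C)O[C@@H]1CO | intermediate
4 | (2S,3R)-3-ethenyl-3-methyloxirane-2-carbaldehyde | C=C[C@@]1(C)O[C@@H]1C=O | intermediate
5 | (R)-2,2-dimethyl-1,3-dioxolane-4-carbaldehyde | O=C[C@H]1COC(C)(C)O1 | starting material
6 | (S)-4-ethynyl-2,2-dimethyl-1,3-dioxolane | C#C[C@H]1COC(C)(C)O1 | intermediate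
7 | Mannich base: N-cyclohexyl-N-{3-[(4S)-2,2-dimethyl-1,3-dioxolan-4-yl]prop-2-yn-1-yl}cyclohexanamine | C(C#C[C@H]1COC(C)(C)O1)N(C1CCCCC1)C1CCCCC1 | intermediate
8 | (S)-2,2-dimethyl-4-(propa-1,2-dien-1-yl)-1,3-dioxolane | C=C=C[C@H]1COC(C)(C)O1 | intermediate
9 | (S)-penta-3,4-diene-1,2-diol | C=C=C[C@H](O)CO | intermediate
10 | (S)-4,5-bis(triethylsilyloxy)penta-1,2-diene | C=C=C[C@H](O[Si](CC)(CC)CC)CO[Si](CC)(CC)CC | intermediate
11 | O-boryl ether: 2-{[(1R,2S,3S)-1-[(2R,3R)-3-ethenyl-3-methyloxiran-2-yl]-2-[1-(4,4,5,5-tetramethyl-1,3,2-dioxaborolan-2-yl)ethenyl]-3,4-bis(triethylsilyloxy)butyl]oxy}-4,4,5,5-tetramethyl-1,3,2-dioxaborolane | C=C(B1OC(C)(C)C(C)(C)O1)[C@@H]([C@@H](OB1OC(C)(C)C(C)(C)O1)[C@H]1O[C@]1(C)C=C)[C@H](O[Si](CC)(CC)CC)CO[Si](CC)(CC)CC | intermediate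
12 | (1R,2S,3S)-1-[(2R,3R)-3-ethenyl-3-methyloxiran-2-yl]-2-[1-(4,4,5,5-tetramethyl-1,3,2-dioxaborolan-2-yl)ethenyl]-3,4-bis(triethylsilyloxy)butan-1-ol | C=C(B1OC(C)(C)C(C)(C)O1)[C@@H]([C@@H](O)[C@H]1O[C@]1(C)C=C)[C@H](O[Si](CC)(CC)CC)CO[Si](CC)(CC)CC | intermediate
13 | (1R,2R,3S)-1-[(2R,3R)-3-ethenyl-3-methyloxiran-2-yl]-2-[1-(4,4,5,5-tetramethyl-1,3,2-dioxaborolan-2-yl)ethenyl]-3,4-bis(triethylsilyloxy)butyl methanesulfonate | C=C(B1OC(C)(C)C(C)(C)O1)[C@@H]([C@@H](OS(C)(=O)=O)[C@H]1O[C@]1(C)C=C)[C@H](O[Si](CC)(CC)CC)CO[Si](CC)(CC)CC | intermediate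
14 | potassium (3R,4S)-3-{(R)-[(2R,3R)-3-ethenyl-3-methyloxiran-2-yl](methanesulfonyloxy)methyl}-2-methylidene-4,5-bis(triethylsilyloxy)pentanoate | C=C(C(=O)[O-])[C@@H]([C@@H](OS(C)(=O)=O)[C@H]1O[C@]1(C)C=C)[C@H](O[Si](CC)(CC)CC)CO[Si](CC)(CC)CC.[K+] | intermediate
15 | (4S,5S)-4-[(1S)-1,2-bis(triethylsilyloxy)ethyl]-5-[(2R,3R)-3-ethenyl-3-methyloxiran-2-yl]-3-methylideneoxolan-2-one | C=C1C(=O)O[C@H]([C@H]2O[C@]2(C)C=C)[C@H]1[C@H](O[Si](CC)(CC)CC)CO[Si](CC)(CC)CC | intermediate
16 | (2S)-2-[(2S,3S)-2-[(2R,3R)-3-ethenyl-3-methyloxiran-2-yl]-4-methylidene-5-oxooxolan-3-yl]-2-(triethylsilyloxy)acetaldehyde | C=C1C(=O)O[C@H]([C@H]2O[C@]2(C)C=C)[C@H]1[C@H](O[Si](CC)(CC)CC)C=O | intermediate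
17 | methyl 2-(triphenylphosphoranylidene)acetate | COC(=O)C=P(c1ccccc1)(c1ccccc1)c1ccccc1 | starting material
18 | acrolein | C=CC=O | starting material
19 | iodo ylide: methyl 2-iodo-2-(triphenylphosphoranylidene)acetate | COC(=O)C(I)=P(c1ccccc1)(c1ccccc1)c1ccccc1 | intermediate
20 | methyl (2Z)-2-iodopenta-2,4-dienoate | C=C/C=C(\I)C(=O)OC | intermediate
21 | methyl (2E)-2-[(1S,2S)-2-[(2S,3S)-2-[(2R,3R)-3-ethenyl-3-methyloxiran-2-yl]-4-methylidene-5-oxooxolan-3-yl]-1-hydroxy-2-(triethylsilyloxy)ethyl]penta-2,4-dienoate | C=C1C(=O)O[C@H]([C@H]2O[C@]2(C)C=C)[C@H]1[C@H](O[Si](CC)(CC)CC)[C@@H](O)/C(C(=O)OC)=C\C=C | intermediate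
22 | methyl (2E)-2-[(1S,2S)-1-(acetyloxy)-2-[(2S,3S)-2-[(2R,3R)-3-ethenyl-3-methyloxiran-2-yl]-4-methylidene-5-oxooxolan-3-yl]-2-(triethylsilyloxy)ethyl]penta-2,4-dienoate | C=C1C(=O)O[C@H]([C@H]2O[C@]2(C)C=C)[C@H]1[C@H](O[Si](CC)(CC)CC)[C@@H](OC(C)=O)/C(C(=O)OC)=C\C=C | intermediate
23 | methyl (2E)-2-[(1S,2S)-1-(acetyloxy)-2-[(2S,3R)-2-[(2R,3R)-3-ethenyl-3-methyloxiran-2-yl]-4-methylidene-5-oxooxolan-3-yl]-2-hydroxyethyl]penta-2,4-dienoate | C=C1C(=O)O[C@H]([C@H]2O[C@]2(C)C=C)[C@H]1[C@H](O)[C@@H](OC(C)=O)/C(C(=O)OC)=C\C=C | intermediate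
24 | (E)-2-methylbut-2-en-1-ol (tiglyl alcohol) | C/C=C(\C)CO | starting material
25 | [(2S,3S)-2,3-dimethyloxiran-2-yl]methanol | OC[C@]1(C)O[C@H]1C | intermediate
26 | epoxy aldehyde: (2R,3S)-2,3-dimethyloxirane-2-carbaldehyde | O=C[C@]1(C)O[C@H]1C | intermediate
27 | (2R,3S)-2,3-dimethyloxirane-2-carboxylic acid | OC(=O)[C@]1(C)O[C@H]1C | intermediate
28 | mixed anhydride: (2R,3S)-2,3-dimethyloxirane-2-carboxylic 2,4,6-trichlorobenzoic anhydride | O=C(OC(=O)c1c(Cl)cc(Cl)cc1Cl)[C@]1(C)O[C@H]1C | intermediate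
29 | methyl (2E)-2-[(1S,2S)-1-(acetyloxy)-2-{[(2R,3S)-2,3-dimethyloxirane-2-carbonyl]oxy}-2-[(2S,3R)-2-[(2R,3R)-3-ethenyl-3-methyloxiran-2-yl]-4-methylidene-5-oxooxolan-3-yl]ethyl]penta-2,4-dienoate | C=C1C(=O)O[C@H]([C@H]2O[C@]2(C)C=C)[C@H]1[C@H](OC(=O)[C@]1(C)O[C@H]1C)[C@@H](OC(C)=O)/C(C(=O)OC)=C\C=C | intermediate
30 | target CNP0229507.5: methyl (4R,5R,6S,7R,8S,9S)-9-acetoxy-8-{[(2R,3S)-2,3-dimethyloxirane-2-carbonyl]oxy}-4,5-epoxy-12-oxo-6,12-epoxygermacra-1(10)E,2Z,11(13)-trien-14-oate | C=C1C(=O)O[C@H]2[C@H]1[C@H](OC(=O)[C@]1(C)O[C@H]1C)[C@@H](OC(C)=O)/C(C(=O)OC)=C\C=C/[C@@]1(C)O[C@H]21 | target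

Total step count: 19. Longest linear sequence: 13 steps (steps 4 to 11, 13 to 15, 18 and 19).

Steps most likely to fail

1. Step 8. The allylcopper species may lose the C8 silyloxy group by β-elimination before it meets the aldehyde, the copper–boryl species may open the vinyl epoxide, or the C8-bearing allyl unit may prefer the face opposite to the one set by catalyst and Felkin control. The fallback sets out from allene 10. Platinum-catalysed diboration of the terminal C=C (Pt(dba)2, PCy3, B2pin2, toluene, 50 °C) should give (4S,2Z)-1,2-bis(4,4,5,5-tetramethyl-1,3,2-dioxaborolan-2-yl)-4,5-bis(triethylsilyloxy)pent-2-ene F1, an allylboronate with no metal able to eliminate. Its uncatalysed allylboration of aldehyde 4 (toluene, 40 °C, chair transition state, Z reagent giving the 6,7-syn adduct) gives O-boryl ether 11 and, after work-up, alcohol 12, where the route is rejoined.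

2. Step 13. Facial selectivity may be low because the ligand-controlled addition is mismatched with the Felkin preference of the alpha-silyloxy aldehyde, and the alkene geometry may erode if the alkenylchromium equilibrates through an oxygen-bound allenoate. The fallback sets out from 16 and 20. Coupling without chiral ligand (CrCl2, NiCl2 cat., DMSO, 23 °C) should favour the Felkin product, the 9-epimer methyl (2E)-2-[(1R,2S)-2-[(2S,3S)-2-[(2R,3R)-3-ethenyl-3-methyloxiran-2-yl]-4-methylidene-5-oxooxolan-3-yl]-1-hydroxy-2-(triethylsilyloxy)ethyl]penta-2,4-dienoate F2. A Mitsunobu reaction with acetic acid (PPh3, diisopropyl azodicarboxylate, AcOH, toluene, 0 °C) then inverts C9 and gives acetate 22 directly, where the route is rejoined.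

3. Step 19. The ruthenium carbene may close onto the lactone methylene C13 to give a seven-membered ring, the diene may oligomerise by cross-metathesis, or closure of the crowded diester may be too slow. The fallback sets out from hydroxy acetate 23. Ring-closing metathesis before the bulky epoxy ester is in place (second-generation Grubbs catalyst, 1,4-benzoquinone, toluene, 1 mM, 80 °C) should give the macrocyclic alcohol, the 8-O-deacyl derivative of the target F3. This is acylated with acid 27 through mixed anhydride 28 under the conditions of step 18 to give target 30.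

Further compounds
F1 | step 8 | (4S,2Z)-1,2-bis(4,4,5,5-tetramethyl-1,3,2-dioxaborolan-2-yl)-4,5-bis(triethylsilyloxy)pent-2-ene | CC1(C)OB(C/C(B2OC(C)(C)C(C)(C)O2)=C\[C@H](O[Si](CC)(CC)CC)CO[Si](CC)(CC)CC)OC1(C)C
F2 | step 13 | methyl (2E)-2-[(1R,2S)-2-[(2S,3S)-2-[(2R,3R)-3-ethenyl-3-methyloxiran-2-yl]-4-methylidene-5-oxooxolan-3-yl]-1-hydroxy-2-(triethylsilyloxy)ethyl]penta-2,4-dienoate | C=C1C(=O)O[C@H]([C@H]2O[C@]2(C)C=C)[C@H]1[C@H](O[Si](CC)(CC)CC)[C@H](O)/C(C(=O)OC)=C\C=C
F3 | step 19 | 8-O-deacyl derivative of the target (free 8-hydroxyl, 9-acetate, macrocycle closed) | C=C1C(=O)O[C@H]2[C@H]1[C@H](O)[C@@H](OC(C)=O)/C(C(=O)OC)=C\C=C/[C@@]1(C)O[C@H]21
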